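**Plan**

1. Ring B is a 1,4-hydroquinone: C2'–OH and C5'–OH are para, the methoxy group sits on C4' beside C5', and C1' carries C2 of ring C. A 4-alkenyl-4-hydroxy-3-methoxycyclobut-2-enone gives exactly this pattern on heating.
2. Cuts, backward: the O5 and O7 benzyl ethers; ring B at C1'–C2' (6π closure) and C2'–C5' (the four-membered ring); alkene back to alkyne; C5'–C6' (acetylide plus methyl semisquarate); C1'–C6' (aldehyde to alkyne); ring C at O1–C2 and C2–C3; two C–OMe bonds of ring A.
3. Forward: ring A is dressed first (double benzylation, dibromination, copper-catalysed double methoxylation), ring C is closed as a chromone-2-carbaldehyde, C6' is added as an alkyne carbon, the cyclobutenone is attached, ring B is formed by thermolysis, and hydrogenolysis ends the route.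
4. Stereochemistry: the target has no stereocentre. The carbinol centre from the acetylide addition is racemic and the Z-alkene from semihydrogenation is only a vehicle; both vanish when ring B aromatises.

Key step: step 10

Remark: the target is achiral, so the cyclobutenone carbinol centre is carried as the racemate; ethyl diethoxyacetate, Me3SiCHN2 and LiAlH(OtBu)3 are taken as purchased reagents.

**Route**

Step 1
Reactants: 1 2',4',6'-trihydroxyacetophenone; 2 benzyl bromide (two equivalents are consumed)
Product: 3 1-[2,4-bis(benzyloxy)-6-hydroxyphenyl]ethan-1-one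
Conditions: BnBr (2.1 equiv), K2CO3, DMF, rt
Reagents that add atoms: benzyl bromide (second equivalent of 2), BrCc1ccccc1
Why: Twofold Williamson etherification alkylates the para hydroxyl and one ortho hydroxyl with one benzyl bromide each, while the other ortho hydroxyl is held in a hydrogen bond to the acetyl carbonyl and should stay free.

Step 2
Reactants: 3 1-[2,4-bis(benzyloxy)-6-hydroxyphenyl]ethan-1-one
Product: 4 1-[2,4-bis(benzyloxy)-3,5-dibromo-6-hydroxyphenyl]ethan-1-one
Conditions: NBS (2.1 equiv), MeCN, 0 °C → rt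
Reagents that add atoms: N-bromosuccinimide, O=C1CCC(=O)N1Br; N-bromosuccinimide (second equivalent), O=C1CCC(=O)N1Br
Why: Electrophilic aromatic bromination should take the only two ring C–H positions, both strongly activated (ortho and para to the free phenol, each flanked by oxygen), faster than the acetyl group can be brominated.

Step 3
Reactants: 4 1-[2,4-bis(benzyloxy)-3,5-dibromo-6-hydroxyphenyl]ethan-1-one
Product: 5 1-[2,4-bis(benzyloxy)-6-hydroxy-3,5-dimethoxyphenyl]ethan-1-one
Conditions: NaOMe (excess), CuBr (20 mol %), DMF–MeOH, 110 °C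
Reagents that add atoms: sodium methoxide, C[O-].[Na+]; sodium methoxide (second equivalent), C[O-].[Na+]
Why: Ullmann-type methoxylation of aryl bromides under monovalent copper catalysis is the standard bromophenol-to-methoxyphenol exchange, and the phenoxide, the ketone (deactivated as its ortho-phenoxide) and the benzyl ethers should tolerate methoxide.

Step 4
Reactants: 5 1-[2,4-bis(benzyloxy)-6-hydroxy-3,5-dimethoxyphenyl]ethan-1-one; 6 ethyl diethoxyacetate
Product: 8 5,7-bis(benzyloxy)-2-(diethoxymethyl)-6,8-dimethoxy-4H-chromen-4-one, via diketone 7 (not isolated)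
Conditions: NaH (3 equiv), THF, 0 °C → reflux; AcOH; then TsOH·H2O (cat.), EtOH, 70 °C
Reagents that add atoms: none
Why: Crossed Claisen condensation of the ketone enolate with the non-enolisable, activated ester gives the 1,3-diketone, and acid-catalysed cyclodehydration of the ortho-hydroxyaryl diketone closes ring C, with ethanol as solvent keeping the acetal intact.

Step 5
Reactants: 8 5,7-bis(benzyloxy)-2-(diethoxymethyl)-6,8-dimethoxy-4H-chromen-4-one
Product: 9 5,7-bis(benzyloxy)-6,8-dimethoxy-4-oxo-4H-chromene-2-carbaldehyde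
Conditions: HCO2H–H2O (4:1), 50 °C
Reagents that add atoms: water, O
Why: Acid-catalysed acetal hydrolysis under conditions that should leave aryl benzyl ethers and the chromone untouched.

Step 6
Reactants: 9 5,7-bis(benzyloxy)-6,8-dimethoxy-4-oxo-4H-chromene-2-carbaldehyde
Product: 10 5,7-bis(benzyloxy)-2-ethynyl-6,8-dimethoxy-4H-chromen-4-one
Conditions: Me3SiCHN2, LiN(iPr)2, THF, −78 °C → rt; AcOH
Reagents that add atoms: trimethylsilyldiazomethane, C[Si](C)(C)C=[N+]=[N-]
Why: Colvin rearrangement (addition of the lithiated diazo reagent to the aldehyde, Peterson-type elimination, loss of N2 and 1,2-hydride shift) gives the terminal alkyne in an aprotic medium, so no alkoxide is present to attack the chromone or the new alkyne.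

Step 7
Reactants: 11 dimethyl squarate
Product: 13 3-methoxycyclobut-3-ene-1,2-dione (methyl semisquarate), via hydroxycyclobutenone 12 (not isolated)
Conditions: LiAlH(OtBu)3, THF, −78 → −20 °C; aq. HCl; then conc. HCl (cat.), CH2Cl2, rt
Reagents that add atoms: water, O
Why: The bulky hydride reduces one carbonyl of the squarate by 1,2-addition, and acid then ionises the carbinol, water is captured at the distal methoxy-bearing carbon and methanol is lost (allylic oxygen transposition), the established way from dialkyl squarates to alkyl semisquarates.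

Step 8
Reactants: 10 5,7-bis(benzyloxy)-2-ethynyl-6,8-dimethoxy-4H-chromen-4-one; 13 3-methoxycyclobut-3-ene-1,2-dione
Product: 15 racemic 5,7-bis(benzyloxy)-2-[(1-hydroxy-2-methoxy-4-oxocyclobut-2-en-1-yl)ethynyl]-6,8-dimethoxy-4H-chromen-4-one, via lithium acetylide 14 (not isolated)
Conditions: LiN(SiMe3)2, THF, −78 °C; then added to 13, THF, −78 °C; AcOH
Reagents that add atoms: none
Why: 1,2-Addition of a lithium acetylide to a cyclobutenedione goes to the carbonyl next to the methoxy-bearing carbon, which is a plain enone carbonyl and more electrophilic than the other (a vinylogous ester), so the carbinol ends up beside C–OMe; the new centre forms as the racemate.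

Step 9
Reactants: 15 racemic 5,7-bis(benzyloxy)-2-[(1-hydroxy-2-methoxy-4-oxocyclobut-2-en-1-yl)ethynyl]-6,8-dimethoxy-4H-chromen-4-one
Product: 16 racemic 5,7-bis(benzyloxy)-2-[(Z)-2-(1-hydroxy-2-methoxy-4-oxocyclobut-2-en-1-yl)ethenyl]-6,8-dimethoxy-4H-chromen-4-one
Conditions: H2 (1 atm), Pd/CaCO3 poisoned with Pb(OAc)2 (Lindlar catalyst), quinoline, EtOAc, rt
Reagents that add atoms: none
Why: Lindlar semihydrogenation adds H2 syn to the alkyne and should give the Z-alkene without touching the benzyl ethers, the chromone or the enol-ether double bond of the cyclobutenone.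

Step 10
Reactants: 16 racemic 5,7-bis(benzyloxy)-2-[(Z)-2-(1-hydroxy-2-methoxy-4-oxocyclobut-2-en-1-yl)ethenyl]-6,8-dimethoxy-4H-chromen-4-one
Product: 19 5,7-bis(benzyloxy)-2-(2,5-dihydroxy-4-methoxyphenyl)-6,8-dimethoxy-4H-chromen-4-one, via dienylketene 17 (not isolated), via cyclohexadienone 18 (not isolated)
Conditions: degassed PhMe, 110 °C, Ar
Reagents that add atoms: none
Why: Thermal conrotatory 4π opening of the cyclobutenone (C1–C4 cleavage) gives dienylketene 17, whose ketene carbon bonds to the chromone-bearing alkene carbon in a thermal disrotatory 6π electrocyclisation to cyclohexa-2,4-dienone 18, and enolisation of 18 gives the hydroquinone. This is the Moore rearrangement of 4-alkenyl-4-hydroxycyclobutenones to hydroquinones. Ring B is thus closed as a six-membered carbocycle by electrocyclisation, the ketene carbon becoming C2'–OH, the carbinol carbon C5'–OH, the methoxy carbon C4', the ring CH C3' and the alkene carbons C6' and C1'. No stereocentre remains, because the racemic carbinol centre becomes sp2 on ring opening and the transient sp3 centre of 18 is lost on tautomerisation. The step needs torquoselectivity, which the free 4-hydroxyl secures: as the stronger donor it rotates outward and turns the alkenyl arm inward, cis to the ketene; the position of OMe was already fixed by the regiochemistry of step 8. Oxygen is excluded so that the hydroquinone is not oxidised to the quinone.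

Step 11
Reactants: 19 5,7-bis(benzyloxy)-2-(2,5-dihydroxy-4-methoxyphenyl)-6,8-dimethoxy-4H-chromen-4-one
Product: 20 5,7-dihydroxy-2-(2,5-dihydroxy-4-methoxyphenyl)-6,8-dimethoxy-4H-chromen-4-one
Conditions: H2 (1 atm), 10% Pd/C, EtOAc–MeOH, rt
Reagents that add atoms: none
Why: Hydrogenolysis of the two aryl benzyl ethers over Pd/C should proceed at room temperature without reducing the flavone C2=C3 bond or cleaving the methyl ethers.

**Compound list**

1 | 2',4',6'-trihydroxyacetophenone | CC(=O)c1c(O)cc(O)cc1O | starting material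
2 | benzyl bromide | BrCc1ccccc1 | starting material
3 | 1-[2,4-bis(benzyloxy)-6-hydroxyphenyl]ethan-1-one | CC(=O)c1c(O)cc(OCc2ccccc2)cc1OCc1ccccc1 | intermediate
4 | 1-[2,4-bis(benzyloxy)-3,5-dibromo-6-hydroxyphenyl]ethan-1-one | CC(=O)c1c(O)c(Br)c(OCc2ccccc2)c(Br)c1OCc1ccccc1 | intermediate
5 | 1-[2,4-bis(benzyloxy)-6-hydroxy-3,5-dimethoxyphenyl]ethan-1-one | CC(=O)c1c(O)c(OC)c(OCc2ccccc2)c(OC)c1OCc1ccccc1 | intermediate
6 | ethyl diethoxyacetate | CCOC(OCC)C(=O)OCC | starting material
7 | 1-[2,4-bis(benzyloxy)-6-hydroxy-3,5-dimethoxyphenyl]-4,4-diethoxybutane-1,3-dione (not isolated) | CCOC(OCC)C(=O)CC(=O)c1c(O)c(OC)c(OCc2ccccc2)c(OC)c1OCc1ccccc1 | intermediate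
8 | 5,7-bis(benzyloxy)-2-(diethoxymethyl)-6,8-dimethoxy-4H-chromen-4-one | CCOC(OCC)c1cc(=O)c2c(OCc3ccccc3)c(OC)c(OCc3ccccc3)c(OC)c2o1 | intermediate
9 | 5,7-bis(benzyloxy)-6,8-dimethoxy-4-oxo-4H-chromene-2-carbaldehyde | O=Cc1cc(=O)c2c(OCc3ccccc3)c(OC)c(OCc3ccccc3)c(OC)c2o1 | intermediate
10 | 5,7-bis(benzyloxy)-2-ethynyl-6,8-dimethoxy-4H-chromen-4-one | C#Cc1cc(=O)c2c(OCc3ccccc3)c(OC)c(OCc3ccccc3)c(OC)c2o1 | intermediate
11 | dimethyl squarate (3,4-dimethoxycyclobut-3-ene-1,2-dione) | COC1=C(OC)C(=O)C1=O | starting material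
12 | racemic 4-hydroxy-2,3-dimethoxycyclobut-2-en-1-one (not isolated) | COC1=C(OC)C(=O)C1O | intermediate
13 | 3-methoxycyclobut-3-ene-1,2-dione (methyl semisquarate) | COC1=CC(=O)C1=O | intermediate
14 | lithium acetylide of 10 (not isolated) | [Li]C#Cc1cc(=O)c2c(OCc3ccccc3)c(OC)c(OCc3ccccc3)c(OC)c2o1 | intermediate
15 | racemic 5,7-bis(benzyloxy)-2-[(1-hydroxy-2-methoxy-4-oxocyclobut-2-en-1-yl)ethynyl]-6,8-dimethoxy-4H-chromen-4-one | COC1=CC(=O)C1(O)C#Cc1cc(=O)c2c(OCc3ccccc3)c(OC)c(OCc3ccccc3)c(OC)c2o1 | intermediate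
16 | racemic 5,7-bis(benzyloxy)-2-[(Z)-2-(1-hydroxy-2-methoxy-4-oxocyclobut-2-en-1-yl)ethenyl]-6,8-dimethoxy-4H-chromen-4-one | COC1=CC(=O)C1(O)/C=C\c1cc(=O)c2c(OCc3ccccc3)c(OC)c(OCc3ccccc3)c(OC)c2o1 | intermediate
17 | (3Z,5Z)-6-[5,7-bis(benzyloxy)-6,8-dimethoxy-4-oxo-4H-chromen-2-yl]-4-hydroxy-3-methoxyhexa-1,3,5-trien-1-one (dienylketene, not isolated) | O=C=C/C(OC)=C(\C=C/c1cc(=O)c2c(OCc3ccccc3)c(OC)c(OCc3ccccc3)c(OC)c2o1)O | intermediate
18 | racemic 6-[5,7-bis(benzyloxy)-6,8-dimethoxy-4-oxo-4H-chromen-2-yl]-4-hydroxy-3-methoxycyclohexa-2,4-dien-1-one (not isolated) | COC1=CC(=O)C(c2cc(=O)c3c(OCc4ccccc4)c(OC)c(OCc4ccccc4)c(OC)c3o2)C=C1O | intermediate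
19 | 5,7-bis(benzyloxy)-2-(2,5-dihydroxy-4-methoxyphenyl)-6,8-dimethoxy-4H-chromen-4-one | COc1cc(O)c(-c2cc(=O)c3c(OCc4ccccc4)c(OC)c(OCc4ccccc4)c(OC)c3o2)cc1O | intermediate
20 | 5,7-dihydroxy-2-(2,5-dihydroxy-4-methoxyphenyl)-6,8-dimethoxy-4H-chromen-4-one | COc1cc(O)c(-c2cc(=O)c3c(O)c(OC)c(O)c(OC)c3o2)cc1O | target

**Step count and risks**

Total step count: 11. Longest linear sequence: 10 steps (steps 1–6 and 8–11 from compound 1); step 7 is a one-step branch from compound 11.

Steps most likely to fail:

Step 8 (acetylide addition). The lithium acetylide 14 is conjugated to the chromone and may add to C2 or C4 of a second chromone before it meets 13. It may also attack the methoxy-bearing carbon of 13 and expel methoxide instead of adding to the carbonyl. The fallback sets out from 10 and comes back at 15, replacing the free carbanion by a silicon-bound one. Alkyne 10 would be C-silylated under amine conditions (Me3SiOTf, Et3N, Zn(OTf)2 cat., CH2Cl2) to 5,7-bis(benzyloxy)-6,8-dimethoxy-2-[(trimethylsilyl)ethynyl]-4H-chromen-4-one F1. F1 and 13 would then be joined by fluoride-catalysed alkynyl transfer (tetrabutylammonium difluorotriphenylsilicate cat., THF, −20 °C), in which only a catalytic amount of hypervalent silicate is present and the silyl group ends on oxygen. This should give racemic 5,7-bis(benzyloxy)-6,8-dimethoxy-2-{[2-methoxy-4-oxo-1-(trimethylsilyloxy)cyclobut-2-en-1-yl]ethynyl}-4H-chromen-4-one F2. Brief treatment with AcOH–H2O–THF would remove the silyl ether and give 15.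

Step 6 (aldehyde to alkyne). The lithiated diazo reagent may add in conjugate fashion to the chromone or open the pyranone, and the base-sensitive 2-ethynylchromone may degrade during warming. The fallback sets out from 9 and comes back at 15, so that neither 10 nor a lithium amide is needed. Corey–Fuchs olefination (CBr4, PPh3, CH2Cl2, 0 °C) would give 5,7-bis(benzyloxy)-2-(2,2-dibromoethenyl)-6,8-dimethoxy-4H-chromen-4-one F3. Dehydrobromination with DBU in DMSO would give 5,7-bis(benzyloxy)-2-(bromoethynyl)-6,8-dimethoxy-4H-chromen-4-one F4. Bromine–magnesium exchange with i-PrMgCl·LiCl in THF at −78 °C would give {[5,7-bis(benzyloxy)-6,8-dimethoxy-4-oxo-4H-chromen-2-yl]ethynyl}magnesium chloride F5, which is added to 13 at −78 °C and gives 15 after aqueous NH4Cl.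

Step 10 (thermolysis). Closure of the dienylketene may be slowed by the inward chromone substituent of the Z-alkene, leaving the ketene open to lactonisation to a butenolide after isomerisation. The hydroquinone may also be oxidised by traces of air, and over-reduction in step 9 would already have eroded the material. The fallback sets out from 15 and comes back at 19, staying with the same four-membered-ring expansion and the same C1'–C2' bond. The alkynyl adduct 15 is heated itself (degassed PhMe, 110 °C): ring opening, closure onto the alkyne and hydrogen transfer from the hydroxyl should give 2-[5,7-bis(benzyloxy)-6,8-dimethoxy-4-oxo-4H-chromen-2-yl]-5-methoxycyclohexa-2,5-diene-1,4-dione F6. Reduction of F6 with aqueous Na2S2O4 (EtOAc–H2O, rt) would give hydroquinone 19, and step 9 is no longer needed.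

**Further compounds**

F1 | step 8 | 5,7-bis(benzyloxy)-6,8-dimethoxy-2-[(trimethylsilyl)ethynyl]-4H-chromen-4-one | C[Si](C)(C)C#Cc1cc(=O)c2c(OCc3ccccc3)c(OC)c(OCc3ccccc3)c(OC)c2o1
F2 | step 8 | racemic 5,7-bis(benzyloxy)-6,8-dimethoxy-2-{[2-methoxy-4-oxo-1-(trimethylsilyloxy)cyclobut-2-en-1-yl]ethynyl}-4H-chromen-4-one | COC1=CC(=O)C1(O[Si](C)(C)C)C#Cc1cc(=O)c2c(OCc3ccccc3)c(OC)c(OCc3ccccc3)c(OC)c2o1
F3 | step 6 | 5,7-bis(benzyloxy)-2-(2,2-dibromoethenyl)-6,8-dimethoxy-4H-chromen-4-one | BrC(Br)=Cc1cc(=O)c2c(OCc3ccccc3)c(OC)c(OCc3ccccc3)c(OC)c2o1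
F4 | step 6 | 5,7-bis(benzyloxy)-2-(bromoethynyl)-6,8-dimethoxy-4H-chromen-4-one | BrC#Cc1cc(=O)c2c(OCc3ccccc3)c(OC)c(OCc3ccccc3)c(OC)c2o1
F5 | step 6 | {[5,7-bis(benzyloxy)-6,8-dimethoxy-4-oxo-4H-chromen-2-yl]ethynyl}magnesium chloride | Cl[Mg]C#Cc1cc(=O)c2c(OCc3ccccc3)c(OC)c(OCc3ccccc3)c(OC)c2o1
F6 | step 10 | 2-[5,7-bis(benzyloxy)-6,8-dimethoxy-4-oxo-4H-chromen-2-yl]-5-methoxycyclohexa-2,5-diene-1,4-dione | COC1=CC(=O)C(=CC1=O)c1cc(=O)c2c(OCc3ccccc3)c(OC)c(OCc3ccccc3)c(OC)c2o1
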